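A direct plan would build ring B first: 2,3-dihydroxybenzaldehyde A1 would be methylated at O2, capped as a pivalate and homologated by a methoxymethylene Wittig reaction and hydrolysis to the arylacetaldehyde A2, whose morpholine enamine A3 would be C-acylated with 2,3,4-trimethoxybenzoyl chloride A4.
Hydrolysis would give the hydroxymethylene ketone A5, an anodic dehydrogenative closure of the enol oxygen onto the free ortho carbon of ring A (O1–C8a) would give the chromone pivalate A6, and methanolysis would free the phenol.
Weak point, the O1–C8a closure: an enol oxygen would have to attack an unactivated aryl C–H in an electrochemical step without precedent, against the resting chelate of A5 and with an oxidisable product, and this on the most advanced material.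
Weak point, the run-up to A2: four linear steps would add one carbon to a benzaldehyde and end in an arylacetaldehyde prone to air oxidation and self-condensation.
Weak point, the pivalate: put on early and taken off last, it would build nothing and would have to survive ylide, acid, amine and base on the way.

**Retrosynthetic overview**
Key disconnection: the C3–C1' bond between ring C and ring B, made by a 1,2-shift of ring B from C2 to C3 of a chalcone (the aryl shift of isoflavone biosynthesis, here with Tl(NO3)3·3H2O, trivalent thallium); the same step raises C2 to the aldehyde level as a dimethyl acetal.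
The chalcone holds every carbon of the target and comes from one Claisen–Schmidt condensation (C2–C3 bond) of two catalogue aromatics that already carry the full oxygen pattern of rings A and B.
Ring order: rings A and B are bought, and ring C closes last at O1–C2 from a phenol oxygen that ring A owns from the start, so no aryl C–H is oxidised and no electrolysis is needed.
No arylacetaldehyde or enamine is made; the two benzyl ethers keep both phenols away from the oxidant and leave in the flask of the ring closure, so the risk sits in the rearrangement alone.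

Key step: step 4

Assumption: 3-hydroxy-2-methoxybenzaldehyde and 1-(6-hydroxy-2,3,4-trimethoxyphenyl)ethan-1-one are taken as catalogue chemicals; the target has no stereocentre, and the stereocentres of the intermediates are racemic and vanish in the last step.

Step 1
Reactants: 1 3-hydroxy-2-methoxybenzaldehyde
Product: 2 3-(benzyloxy)-2-methoxybenzaldehyde
Conditions: BnBr (1.1 equiv), K2CO3 (1.5 equiv), DMF, rt
Reagents that add atoms: benzyl bromide, BrCc1ccccc1
Why: Williamson ether synthesis, in which the phenoxide formed by K2CO3 is benzylated in an SN2 reaction while the aldehyde and the aryl methyl ether are inert.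

Step 2
Reactants: 3 1-(6-hydroxy-2,3,4-trimethoxyphenyl)ethan-1-one
Product: 4 1-[6-(benzyloxy)-2,3,4-trimethoxyphenyl]ethan-1-one
Conditions: BnBr (1.2 equiv), K2CO3 (2 equiv), DMF, 70 °C
Reagents that add atoms: benzyl bromide, BrCc1ccccc1
Why: Williamson ether synthesis on the chelated ortho-hydroxy ketone, which needs DMF and gentle heat to break the hydrogen bond, while carbonate does not alkylate the methyl ketone.

Step 3
Reactants: 2 3-(benzyloxy)-2-methoxybenzaldehyde; 4 1-[6-(benzyloxy)-2,3,4-trimethoxyphenyl]ethan-1-one
Product: 5 (E)-1-[6-(benzyloxy)-2,3,4-trimethoxyphenyl]-3-[3-(benzyloxy)-2-methoxyphenyl]prop-2-en-1-one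
Conditions: KOH (50 % aq., 3 equiv), EtOH, rt
Reagents that add atoms: none
Why: Claisen–Schmidt (crossed aldol) condensation in which only 4 can form an enolate and only 2 offers a non-enolisable aldehyde, and E1cB loss of water gives the conjugated enone in its thermodynamic E form, whose geometry is consumed in step 4 anyway.

Step 4
Reactants: 5 (E)-1-[6-(benzyloxy)-2,3,4-trimethoxyphenyl]-3-[3-(benzyloxy)-2-methoxyphenyl]prop-2-en-1-one
Product: 6 1-[6-(benzyloxy)-2,3,4-trimethoxyphenyl]-2-[3-(benzyloxy)-2-methoxyphenyl]-3,3-dimethoxypropan-1-one (racemic)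
Conditions: Tl(NO3)3·3H2O (1.15 equiv), MeOH–HC(OMe)3 (3:1), 0 °C → rt
Reagents that add atoms: methanol, CO
Why: Oxidative 1,2-aryl migration of a chalcone with thallium trinitrate, the chemical counterpart of the aryl shift of isoflavone biosynthesis: the trivalent thallium electrophile adds to the enone C=C with methanol entering at the benzylic carbon (later C2), and heterolysis of the weak C–Tl bond at the α-carbon (later C3) is assisted by ring B, which bridges as a phenonium ion and ends on C3, while the methoxycarbenium ion left at C2 is trapped by methanol as the dimethyl acetal and thallium leaves in its monovalent state. The closest known reaction type is this very rearrangement of 2'-alkoxychalcones to 1,2-diaryl-3,3-dimethoxypropan-1-ones, a standard entry to polyoxygenated isoflavones. No ring closes here; the pyranone follows in step 5. The one new stereocentre (the later C3) forms as a racemate without control and needs none, because it becomes sp2 in step 5. The step needs migration of ring B and not of ring A, which is secured by the ortho-methoxy group of ring B (it stabilises the benzylic cation and the phenonium ion) and by the doubly ortho-substituted, twisted aroyl group, which resists the ketal formation from which ring A would migrate; it also needs oxidation of the enone before the electron-rich rings, which is secured by capping both phenols as benzyl ethers so that no p-methoxyphenol is offered to the oxidant.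

Step 5
Reactants: 6 1-[6-(benzyloxy)-2,3,4-trimethoxyphenyl]-2-[3-(benzyloxy)-2-methoxyphenyl]-3,3-dimethoxypropan-1-one
Product: 9 3-(3-hydroxy-2-methoxyphenyl)-5,6,7-trimethoxy-4H-chromen-4-one, via bis-phenol keto acetal 7 (not isolated), via 2-methoxyisoflavanone 8 (not isolated)
Conditions: H2 (1 atm), Pd/C (10 %), EtOAc, rt; filtration; then HCl (3 M aq., cat.), MeOH, 60 °C
Reagents that add atoms: none
Why: Hydrogenolysis of both aryl benzyl ethers over Pd/C is done while C3 is still sp3, so no chromone double bond is exposed to hydrogen, and acid then turns the acetal into an oxocarbenium ion that the ring A phenol traps in a 6-exo-trig closure (O1–C2) to the 2-methoxyisoflavanone, which loses methanol to the 4-pyranone and erases the stereocentre at C3; dilute HCl in methanol leaves the aryl methyl ethers intact.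

**Compound list**
1 | 3-hydroxy-2-methoxybenzaldehyde | COc1c(O)cccc1C=O | starting material
2 | 3-(benzyloxy)-2-methoxybenzaldehyde | COc1c(OCc2ccccc2)cccc1C=O | intermediate
3 | 1-(6-hydroxy-2,3,4-trimethoxyphenyl)ethan-1-one | CC(=O)c1c(O)cc(OC)c(OC)c1OC | starting material
4 | 1-[6-(benzyloxy)-2,3,4-trimethoxyphenyl]ethan-1-one | CC(=O)c1c(OCc2ccccc2)cc(OC)c(OC)c1OC | intermediate
5 | (E)-1-[6-(benzyloxy)-2,3,4-trimethoxyphenyl]-3-[3-(benzyloxy)-2-methoxyphenyl]prop-2-en-1-one | COc1c(OCc2ccccc2)cccc1/C=C/C(=O)c1c(OCc2ccccc2)cc(OC)c(OC)c1OC | intermediate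
6 | 1-[6-(benzyloxy)-2,3,4-trimethoxyphenyl]-2-[3-(benzyloxy)-2-methoxyphenyl]-3,3-dimethoxypropan-1-one (racemic) | COC(OC)C(c1cccc(OCc2ccccc2)c1OC)C(=O)c1c(OCc2ccccc2)cc(OC)c(OC)c1OC | intermediate
7 | 2-(3-hydroxy-2-methoxyphenyl)-1-(6-hydroxy-2,3,4-trimethoxyphenyl)-3,3-dimethoxypropan-1-one (racemic) | COC(OC)C(c1cccc(O)c1OC)C(=O)c1c(O)cc(OC)c(OC)c1OC | intermediate
8 | 3-(3-hydroxy-2-methoxyphenyl)-2,5,6,7-tetramethoxy-2,3-dihydro-4H-chromen-4-one (mixture of diastereomers, racemic) | COC1Oc2cc(OC)c(OC)c(OC)c2C(=O)C1c1cccc(O)c1OC | intermediate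
9 | 3-(3-hydroxy-2-methoxyphenyl)-5,6,7-trimethoxy-4H-chromen-4-one (3'-hydroxy-2',5,6,7-tetramethoxyisoflavone) | COc1cc2occ(-c3cccc(O)c3OC)c(=O)c2c(OC)c1OC | target

Total step count: 5. Longest linear sequence: 4 steps (1 → 2 → 5 → 6 → 9, or 3 → 4 → 5 → 6 → 9).

**Steps most likely to fail**

Step 4 (oxidative aryl shift). The oxidant, or the nitric acid it sets free, may attack the electron-rich ring A before the hindered, twisted enone is methoxythallated, or ring A may migrate by way of a ketal. The fallback sets out from 5 and comes back at 9. Weitz–Scheffer epoxidation (H2O2, NaOH, MeOH–THF, 0 °C) would give the racemic trans-epoxide {(2R*,3S*)-3-[3-(benzyloxy)-2-methoxyphenyl]oxiran-2-yl}[6-(benzyloxy)-2,3,4-trimethoxyphenyl]methanone F1. BF3·OEt2 (CH2Cl2, −20 °C) would open it at the benzylic carbon, and a 1,2-shift of the aroyl group (Meinwald-type rearrangement of an epoxy ketone) would give the formyl ketone 2-[3-(benzyloxy)-2-methoxyphenyl]-3-[6-(benzyloxy)-2,3,4-trimethoxyphenyl]-3-oxopropanal F2. F2 has the connectivity of 6 and is reached without any oxidant for arenes. Hydrogenolysis (H2, Pd/C, EtOAc) to the bis-phenol 2-(3-hydroxy-2-methoxyphenyl)-3-(6-hydroxy-2,3,4-trimethoxyphenyl)-3-oxopropanal F3 (not isolated) and the acid of step 5 would then give 9 by cyclodehydration.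

Step 5 (hydrogenolysis, then ring closure). Hydrogenolysis may stall at the hindered ring A ether or run on to reduction of the aryl ketone. If the catalyst support starts the ring closure early, C2=C3 may also be reduced. The fallback sets out from 1 and 3 and comes back at 9, with acid-labile ethers in place of benzyl so that the route needs no hydrogenation.
- MOMCl with iPr2NEt (CH2Cl2) would turn 1 into 2-methoxy-3-(methoxymethoxy)benzaldehyde F4.
- MOMCl with NaH (DMF) would turn 3 into 1-[2,3,4-trimethoxy-6-(methoxymethoxy)phenyl]ethan-1-one F5.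
- Claisen–Schmidt condensation as in step 3 would give (E)-3-[2-methoxy-3-(methoxymethoxy)phenyl]-1-[2,3,4-trimethoxy-6-(methoxymethoxy)phenyl]prop-2-en-1-one F6.
- The thallium trinitrate rearrangement as in step 4 would give 3,3-dimethoxy-2-[2-methoxy-3-(methoxymethoxy)phenyl]-1-[2,3,4-trimethoxy-6-(methoxymethoxy)phenyl]propan-1-one F7.
- HCl in MeOH at 60 °C would then remove both acetal protecting groups and close ring C to 9 in one acid operation.

Step 3 (condensation). The doubly ortho-substituted ketone may condense slowly, so that Cannizzaro reaction of 2 and Michael addition of the enolate of 4 to 5 take over. The fallback sets out from 4 and 2 and comes back at 5. A directed aldol addition of the lithium enolate of 4 (LiN(SiMe3)2, THF, −78 °C) to 2 would give the β-hydroxy ketone 1-[6-(benzyloxy)-2,3,4-trimethoxyphenyl]-3-[3-(benzyloxy)-2-methoxyphenyl]-3-hydroxypropan-1-one F8 (racemic) without reversible, strongly basic conditions. A separate acid-catalysed dehydration (p-TsOH cat., toluene, 50 °C) would then give 5.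

**Further compounds**
F1 | step 4 | {(2R*,3S*)-3-[3-(benzyloxy)-2-methoxyphenyl]oxiran-2-yl}[6-(benzyloxy)-2,3,4-trimethoxyphenyl]methanone (trans, racemic, one enantiomer drawn) | O=C([C@H]1O[C@@H]1c1cccc(OCc2ccccc2)c1OC)c1c(OCc2ccccc2)cc(OC)c(OC)c1OC
F2 | step 4 | 2-[3-(benzyloxy)-2-methoxyphenyl]-3-[6-(benzyloxy)-2,3,4-trimethoxyphenyl]-3-oxopropanal (racemic) | O=CC(c1cccc(OCc2ccccc2)c1OC)C(=O)c1c(OCc2ccccc2)cc(OC)c(OC)c1OC
F3 | step 4 | 2-(3-hydroxy-2-methoxyphenyl)-3-(6-hydroxy-2,3,4-trimethoxyphenyl)-3-oxopropanal (racemic) | O=CC(c1cccc(O)c1OC)C(=O)c1c(O)cc(OC)c(OC)c1OC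
F4 | step 5 | 2-methoxy-3-(methoxymethoxy)benzaldehyde | COCOc1cccc(C=O)c1OC
F5 | step 5 | 1-[2,3,4-trimethoxy-6-(methoxymethoxy)phenyl]ethan-1-one | CC(=O)c1c(OCOC)cc(OC)c(OC)c1OC
F6 | step 5 | (E)-3-[2-methoxy-3-(methoxymethoxy)phenyl]-1-[2,3,4-trimethoxy-6-(methoxymethoxy)phenyl]prop-2-en-1-one | COCOc1cccc(/C=C/C(=O)c2c(OCOC)cc(OC)c(OC)c2OC)c1OC
F7 | step 5 | 3,3-dimethoxy-2-[2-methoxy-3-(methoxymethoxy)phenyl]-1-[2,3,4-trimethoxy-6-(methoxymethoxy)phenyl]propan-1-one (racemic) | COCOc1cccc(C(C(OC)OC)C(=O)c2c(OCOC)cc(OC)c(OC)c2OC)c1OC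
F8 | step 3 | 1-[6-(benzyloxy)-2,3,4-trimethoxyphenyl]-3-[3-(benzyloxy)-2-methoxyphenyl]-3-hydroxypropan-1-one (racemic) | COc1c(OCc2ccccc2)cccc1C(O)CC(=O)c1c(OCc2ccccc2)cc(OC)c(OC)c1OC
A1 | direct plan | 2,3-dihydroxybenzaldehyde | O=Cc1cccc(O)c1O
A2 | direct plan | 2-methoxy-3-(2-oxoethyl)phenyl pivalate | O=CCc1cccc(OC(=O)C(C)(C)C)c1OC
A3 | direct plan | 2-methoxy-3-[(E)-2-(morpholin-4-yl)ethenyl]phenyl pivalate | COc1c(/C=C/N2CCOCC2)cccc1OC(=O)C(C)(C)C
A4 | direct plan | 2,3,4-trimethoxybenzoyl chloride | COc1ccc(C(Cl)=O)c(OC)c1OC
A5 | direct plan | (Z)-3-hydroxy-2-[2-methoxy-3-(pivaloyloxy)phenyl]-1-(2,3,4-trimethoxyphenyl)prop-2-en-1-one | O/C=C(\C(=O)c1ccc(OC)c(OC)c1OC)c1cccc(OC(=O)C(C)(C)C)c1OC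
A6 | direct plan | 2-methoxy-3-(5,6,7-trimethoxy-4-oxo-4H-chromen-3-yl)phenyl pivalate | COc1cc2occ(-c3cccc(OC(=O)C(C)(C)C)c3OC)c(=O)c2c(OC)c1OC
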